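## The problem

The target, procyanidin B3 3,3'-di-O-gallate, consists of two (2R,3S)-flavan-3-ol (catechin) units joined by a single bond from C4 of the upper unit (rings A, B, C; unprimed atoms) to C8' of the lower unit (rings D, E, F; primed atoms), with a galloyl ester on O3 and on O3'. Of its five stereocentres, the two of the lower unit are those of (+)-catechin and can be bought, whereas the upper triad C2 (R), C3 (S), C4 (S) has to be made. The interflavan bond must go to C8' and not to C6', and it must form without oligomerisation. In the upper triad C3–O and C4–H lie on one face of ring C and the C2 aryl on the other, so a single syn addition of H and OH across a C3=C4 double bond, from the face remote from the C2 aryl, would create C3 and C4 together; C2 alone can therefore control both. The compound tolerates little: fourteen free phenols oxidise in air or base, the gallates are base-labile, the C4–C8' bond is cleaved by acid, and the benzylic C2–O bonds of free flavanols open to quinone methides in base or on heating. All phenols are therefore carried as benzyl ethers until a final neutral hydrogenolysis, and an ester already in place is exposed only to near-neutral reagents. The enabling feature is that C4 is a diarylmethine bonded to C4a of ring A and to C8' of ring D within the sequence O1–C2–C3–C4. Read back to an alkyne C3≡C4 carrying ring D, this sequence is an aryl propargyl ether whose ring A carbon ortho to O1 can add to C4 in a 6-endo sense, the triple bond being polarised toward C4 by the electron-rich ring D.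

## Retrosynthesis

**17 to 16 to 15 and 4.** The fourteen O–benzyl bonds are cut last (16), then the ester C–O bond of the upper unit, giving alcohol 15 and acid 4. Compound 15 has one free hydroxyl, so the esterification needs no site selectivity. The forward steps must acylate a hindered secondary alcohol and then remove the benzyl groups without touching the esters or the C4–C8' bond.

**15 to 13 (via 14).** The C3–O and C4–H bonds are cut together. Cutting C4–C8' at this stage instead (cation condensation) would leave regiochemistry and oligomerisation open and would ask C3 to control C4. The chosen cut leaves flav-3-ene 13, which has two stereocentres fewer in the upper unit. The forward hydroboration must add syn, place boron on C3, come from the face opposite the C2 aryl, and spare the gallate already on O3'.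

**13 to 12.** The C4–C4a bond is cut, opening ring C to aryl propargyl ether 12. Cutting O1–C2 instead would make or scramble C2 in the ring closure; the chosen cut leaves C2 as a spectator. The forward reaction must close 6-endo at C4 without ionising the C2–O bond.

**12 to 11 and 5.** The C8'–C(sp) bond is cut (Sonogashira). This divides the molecule into halves of similar size: 5 carries both lower stereocentres, the lower gallate and, through the site of its iodine, the 8-linkage; 11 carries the one new stereocentre. Coupling before etherification is rejected because an aryl group on the alkyne would make the carbinol ionise too easily for a stereospecific etherification.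

**5 to 3 and 4.** The ester C–O bond of the lower unit is cut. Placing this gallate on iodide 3, and not on a dimer at the end, has three consequences.
- Each ester is formed on a compound with a single hydroxyl.
- O3' is masked during the palladium/copper and gold steps, where a free hydroxyl could add to the activated alkyne.
- The ester is introduced in the short catechin branch.

The price is that one aryl ester must pass through hydroboration–oxidation. This is met by the slow reaction of BH3·SMe2 with benzoates and by a near-neutral perborate oxidation.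

**11 to 9 and 10.** The C2–O1 bond is cut (Mitsunobu displacement with inversion). A copper-catalysed enantioconvergent propargylic etherification of a racemic ester is attractive, but 10 is a phloroglucinol diether and, toward a soft copper allenylidene, liable to react at carbon. Displacement at an alkoxyphosphonium fixes attack at oxygen. The forward reaction must invert cleanly; the electron-withdrawing terminal ethynyl group disfavours ionisation.

**9 to 8 to 6 and 7.** The C2–C3 bond is cut to aldehyde 6 and silylacetylene 7 (enantioselective alkynylation, then desilylation). This is the one reagent-controlled stereocentre of the route.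

**3 to 2 to 1.** The C8–I bond and four O–benzyl bonds are cut back to (+)-catechin 1. Iodination must select C8 over C6 and over ring B.

## Roads not taken

Alternative 1: two-directional epoxide opening. The cut is at O1–C2 and O1'–C2' together. In the forward step fluoride would free both phenols of the bis-silyl bis-epoxide A1, and camphorsulfonic acid would let each phenol open its neighbouring trans-epoxide at the benzylic carbon with inversion. This closes rings C and F and gives the octa-O-benzyl dimer diol A2, which esterification of both hydroxyls with acid 4 would convert into 16.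
- Merits: two rings form in one operation. All four C2/C3 centres come from reagent-controlled epoxidation of E-alkenes, so no substrate-controlled hydroboration of a crowded alkene is needed and no ester has to pass through a borane step. In these respects it is better than the chosen plan, and its endgame is one step shorter.
- Weak points: A1 cannot come from catechin. Its C4 diarylmethine centre must be set on an acyclic frame with nothing cyclic to control it, and both three-carbon chains must be built on a hexasubstituted ring D. Epoxides next to a 3,4-bis(benzyloxy)phenyl group ionise readily, so the inversion at C2 and C2' that gives the trans relationship can leak, twice. 5-exo attack at C3 also competes.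
- Comparison: the chosen plan buys the lower unit with its two centres, needs one controlling centre instead of five, and is far shorter before the key step.

Alternative 2: ortho-quinone methide cycloaddition. The cut is at C3–C4 and O1–C2. Acid would open the boronate ring of benzodioxaborin A3 at its benzylic C–O bond and release a ring A heterodiene with the lower unit on its methide carbon. Hetero-Diels–Alder addition of the (E)-enol gallate A4 would close ring C and give A5, which is identical with 16.
- Merits: it is the most convergent road. Ring C, the upper gallate and three stereocentres arrive in one step, and only hydrogenolysis remains. It needs two steps fewer after the key step than the chosen plan, and the E geometry of A4 translates directly into the 2,3-trans relationship.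
- Weak points: the heterodiene is planar and its only chiral element is the lower unit on a freely rotating aryl bond, so nothing reliable selects the face and hence the absolute configuration of the upper triad. The 3,4 relationship rests on an unsecured endo/exo preference. An enol ester is an electron-poor partner for an inverse-demand diene that ring D stabilises as a diarylcarbenium. Preparation of A3 adds its own uncertain steps.
- Comparison: the chosen plan traces every stereocentre to a defined control element, at the price of two more steps after ring closure.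

Alternative 3: ring A from a triketide. The cut removes ring A down to the dioxohexanoate A6. LDA would drive Claisen closure and aromatisation of ring A, and on acidification a new phenol would condense with the aryl ketone to give the 4H-chromene A7 with C4 already in place. Hydroboration anti to the C4 aryl would then set C2 and C3.
- Merits: C4, the centre that defines the interflavan bond, is set explicitly and not by facial selectivity at a crowded alkene. Ring D cannot be attacked at the wrong position.
- Weak points: A6 is long to make. Its C4 centre sits beta to two acidic sites and can be lost by retro-Michael cleavage under LDA. Aldol closure competes with Claisen closure. A7 has two free phenols that need a further benzylation, and it is an acid- and air-sensitive enol ether. Ring A is built from scratch although it is available as phenol 10.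
- Comparison: the chosen plan uses ring A as bought and relays from a C2 centre made by standard asymmetric alkynylation; alternative 3 is superior only in how directly it sets C4.

Key step: step 8

Assumption: (R,R)-ProPhenol is taken to deliver the (S)-carbinol 8; if the sense of induction is opposite for this aldehyde, the equally available (S,S)-ligand is used and nothing else changes.

## Route

Step 1
Reactants: 1 (+)-catechin
Product: 2 (2R,3S)-5,7-bis(benzyloxy)-2-[3,4-bis(benzyloxy)phenyl]chroman-3-ol (tetra-O-benzylcatechin)
Conditions: BnBr (4.4 equiv), K2CO3, DMF, 0 °C to rt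
Reagents that add atoms: benzyl bromide, BrCc1ccccc1
Why: Williamson ether synthesis; the four phenols are alkylated under carbonate while the far less acidic secondary 3-hydroxyl stays free, and the mild base at or below room temperature avoids epimerisation at C2, so both stereocentres of catechin are retained.

Step 2
Reactants: 2 tetra-O-benzylcatechin
Product: 3 (2R,3S)-5,7-bis(benzyloxy)-2-[3,4-bis(benzyloxy)phenyl]-8-iodochroman-3-ol
Conditions: N-iodosuccinimide (1.05 equiv), CH2Cl2, −20 to 0 °C, dark
Reagents that add atoms: N-iodosuccinimide, O=C1CCC(=O)N1I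
Why: Electrophilic aromatic iodination; the phloroglucinol-type ring A is far more nucleophilic than ring B, and C8 (next to the ring oxygen) should react before C6 (between two benzyloxy groups), as in the known C8 bromination of this ether with N-bromosuccinimide.

Step 3
Reactants: 3 8-iodo-tetra-O-benzylcatechin; 4 3,4,5-tris(benzyloxy)benzoic acid
Product: 5 (2R,3S)-5,7-bis(benzyloxy)-2-[3,4-bis(benzyloxy)phenyl]-8-iodochroman-3-yl 3,4,5-tris(benzyloxy)benzoate
Conditions: DCC, DMAP, CH2Cl2, 0 °C to rt
Reagents that add atoms: none
Why: Steglich esterification; the acylpyridinium formed from the O-acylisourea and DMAP acylates the only free hydroxyl at oxygen, so C3 keeps its configuration. The aryl iodide and the benzyl ethers are inert, and the ester masks O3' through the coupling and gold steps.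

Step 4
Reactants: 6 3,4-bis(benzyloxy)benzaldehyde; 7 ethynyltrimethylsilane
Product: 8 (S)-1-[3,4-bis(benzyloxy)phenyl]-3-(trimethylsilyl)prop-2-yn-1-ol
Conditions: Me2Zn, (R,R)-ProPhenol (10 mol %), Ph3PO (20 mol %), toluene, 0 to 4 °C; aq. NH4Cl
Reagents that add atoms: none
Why: Catalytic enantioselective alkynylation of an aryl aldehyde; the dinuclear zinc alkoxide formed from Me2Zn and the ligand holds the alkynylzinc and the aldehyde together and selects one carbonyl face, creating the carbinol centre that becomes C2 of the upper unit after the inversion of step 6.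

Step 5
Reactants: 8 (S)-silyl carbinol
Product: 9 (R)-1-[3,4-bis(benzyloxy)phenyl]prop-2-yn-1-ol
Conditions: K2CO3 (cat.), MeOH–THF, rt
Reagents that add atoms: none
Why: Methoxide-mediated protodesilylation of the alkynylsilane; no bond to the carbinol centre is touched, and the descriptor changes from S to R only because the alkynyl group falls in priority.

Step 6
Reactants: 9 (R)-propargylic alcohol; 10 3,5-bis(benzyloxy)phenol
Product: 11 (S)-1-[3,4-bis(benzyloxy)phenyl]prop-2-yn-1-yl 3,5-bis(benzyloxy)phenyl ether
Conditions: PPh3, DIAD, toluene, −20 to 0 °C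
Reagents that add atoms: none
Why: Mitsunobu etherification; the phenoxide displaces the alkoxyphosphonium in an SN2 step with inversion, which sets the C2 configuration and confines attack to oxygen, while the non-polar solvent, low temperature and electron-withdrawing terminal ethynyl group disfavour ionisation.

Step 7
Reactants: 11 (S)-aryl propargyl ether; 5 8-iodo gallate
Product: 12 (2R,3S)-5,7-bis(benzyloxy)-2-[3,4-bis(benzyloxy)phenyl]-8-{(3R)-3-[3,4-bis(benzyloxy)phenyl]-3-[3,5-bis(benzyloxy)phenoxy]prop-1-yn-1-yl}chroman-3-yl 3,4,5-tris(benzyloxy)benzoate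
Conditions: PdCl2(PPh3)2 (5 mol %), CuI (10 mol %), Et3N, DMF, degassed, 45–55 °C
Reagents that add atoms: none
Why: Sonogashira coupling; zerovalent palladium inserts into the C8–I bond, the copper acetylide transmetallates and reductive elimination forms C8'–C(sp), with no bond to the propargylic centre broken and the ester and benzyl ethers untouched. Any minor enantiomer of 11 becomes a diastereomer of 12 that chromatography can remove.

Step 8
Reactants: 12 aryl propargyl ether
Product: 13 (2R,3S)-5,7-bis(benzyloxy)-2-[3,4-bis(benzyloxy)phenyl]-8-{(2S)-5,7-bis(benzyloxy)-2-[3,4-bis(benzyloxy)phenyl]-2H-chromen-4-yl}chroman-3-yl 3,4,5-tris(benzyloxy)benzoate (4-(3-O-galloylcatechin-8-yl)flav-3-ene)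
Conditions: Ph3PAuNTf2 (5 mol %), 4 Å MS, CH2Cl2, −20 to 0 °C
Reagents that add atoms: none
Why: The cationic monovalent gold centre of Ph3PAuNTf2 binds the alkyne and slips toward C3, because the trioxygenated ring D donates into the triple bond and the propargylic oxygen withdraws from C3, so that positive charge builds on C4. The ring A carbon ortho to the ether oxygen (either one, the 3,5-bis(benzyloxy)phenyl ring being symmetric) attacks C4 anti to gold in a Friedel–Crafts manner, the arenium ion loses its proton, and protodeauration of the C3 vinylgold releases 13 and the catalyst. The closest known reaction type is the gold- or platinum-catalysed intramolecular hydroarylation of aryl propargyl ethers to 2H-chromenes. Ring C closes in the 6-endo-dig mode by forming C4–C4a; the 5-exo mode would place the charge on C3, away from the donor aryl. No stereocentre is created: none of the four bonds at C2 is broken, so its configuration is that fixed in steps 4 and 6, and the gallate on O3' is a spectator. The step needs chemoselectivity for carbon attack by ring A over ionisation of the doubly activated C2–O bond, over attack of a ring D ether oxygen on the activated alkyne, and over the thermal Claisen and oxa-6π path through an achiral ring-opened quinone methide. This is secured by the high nucleophilicity of the phloroglucinol-type ring A, by a silver-free and acid-free catalyst with a non-coordinating counter-ion, and by working at or below 0 °C.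

Step 9
Reactants: 13 4-(3-O-galloylcatechin-8-yl)flav-3-ene
Product: 15 undeca-O-benzyl procyanidin B3 3'-O-gallate with the upper 3-hydroxyl free, via C3 alkylborane 14 (not isolated)
Conditions: BH3·SMe2 (3 equiv), THF, 0 °C to rt; then NaBO3·4H2O, THF–H2O, rt
Reagents that add atoms: sodium perborate tetrahydrate NaBO3·4H2O, [Na+].[Na+].O[B-]1(O)OO[B-](O)(O)OO1; borane–dimethyl sulfide, C[S+](C)[BH3-] (boron appears in 14 only)
Why: Hydroboration–oxidation; borane adds syn, with boron on the less substituted C3 and hydrogen on the diaryl-substituted C4, from the face opposite the adjacent C2 aryl, and oxidation with retention gives C3–OH trans to the C2 aryl and C4–H cis to C3–OH, so C2 sets C3 (S) and C4 (S), as known for flav-3-enes giving 2,3-trans-flavan-3-ols. The electron-rich aryl ester is reduced only slowly by BH3·SMe2 at or below room temperature, and the weakly basic perborate oxidation spares it.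

Step 10
Reactants: 15 undeca-O-benzyl procyanidin B3 3'-O-gallate; 4 3,4,5-tris(benzyloxy)benzoic acid
Product: 16 tetradeca-O-benzyl procyanidin B3 3,3'-di-O-gallate
Conditions: DCC, DMAP, CH2Cl2, rt
Reagents that add atoms: none
Why: Steglich esterification of the single remaining hydroxyl; acylation takes place at oxygen, so no stereocentre is affected, and the neutral conditions leave the first gallate and the C4–C8' bond alone.

Step 11
Reactants: 16 tetradeca-O-benzyl digallate
Product: 17 procyanidin B3 3,3'-di-O-gallate (target)
Conditions: H2 (1 atm), Pd(OH)2/C, THF–MeOH–H2O, rt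
Reagents that add atoms: none
Why: Catalytic hydrogenolysis of the fourteen benzyl ethers under neutral conditions, which spare the gallate esters, the ring C and ring F ethers and the C4–C8' bond; no stereocentre is involved.

## Compound list

1 | (+)-catechin, (2R,3S) | O[C@H]1Cc2c(O)cc(O)cc2O[C@@H]1c1ccc(O)c(O)c1 | starting material
2 | (2R,3S)-5,7-bis(benzyloxy)-2-[3,4-bis(benzyloxy)phenyl]chroman-3-ol | O[C@H]1Cc2c(OCc4ccccc4)cc(OCc4ccccc4)cc2O[C@@H]1c1ccc(OCc4ccccc4)c(OCc4ccccc4)c1 | intermediate
3 | (2R,3S)-5,7-bis(benzyloxy)-2-[3,4-bis(benzyloxy)phenyl]-8-iodochroman-3-ol | O[C@H]1Cc2c(OCc4ccccc4)cc(OCc4ccccc4)c(I)c2O[C@@H]1c1ccc(OCc4ccccc4)c(OCc4ccccc4)c1 | intermediate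
4 | 3,4,5-tris(benzyloxy)benzoic acid | OC(=O)c1cc(OCc2ccccc2)c(OCc2ccccc2)c(OCc2ccccc2)c1 | starting material
5 | (2R,3S)-5,7-bis(benzyloxy)-2-[3,4-bis(benzyloxy)phenyl]-8-iodochroman-3-yl 3,4,5-tris(benzyloxy)benzoate | O=C(O[C@H]1Cc2c(OCc4ccccc4)cc(OCc4ccccc4)c(I)c2O[C@@H]1c1ccc(OCc4ccccc4)c(OCc4ccccc4)c1)c1cc(OCc4ccccc4)c(OCc4ccccc4)c(OCc4ccccc4)c1 | intermediate
6 | 3,4-bis(benzyloxy)benzaldehyde | O=Cc1ccc(OCc2ccccc2)c(OCc2ccccc2)c1 | starting material
7 | ethynyltrimethylsilane | C#C[Si](C)(C)C | starting material
8 | (S)-1-[3,4-bis(benzyloxy)phenyl]-3-(trimethylsilyl)prop-2-yn-1-ol | C[Si](C)(C)C#C[C@@H](O)c1ccc(OCc4ccccc4)c(OCc4ccccc4)c1 | intermediate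
9 | (R)-1-[3,4-bis(benzyloxy)phenyl]prop-2-yn-1-ol | C#C[C@@H](O)c1ccc(OCc4ccccc4)c(OCc4ccccc4)c1 | intermediate
10 | 3,5-bis(benzyloxy)phenol | Oc1cc(OCc2ccccc2)cc(OCc2ccccc2)c1 | starting material
11 | (S)-1-[3,4-bis(benzyloxy)phenyl]prop-2-yn-1-yl 3,5-bis(benzyloxy)phenyl ether | C#C[C@H](Oc1cc(OCc4ccccc4)cc(OCc4ccccc4)c1)c1ccc(OCc4ccccc4)c(OCc4ccccc4)c1 | intermediate
12 | aryl propargyl ether, precursor of the key step: (3R) at the propargylic carbon, lower unit (2R,3S) with O3' as its tri-O-benzylgallate | C(#Cc2c(OCc4ccccc4)cc(OCc4ccccc4)c3c2O[C@H](c2ccc(OCc4ccccc4)c(OCc4ccccc4)c2)[C@@H](OC(=O)c2cc(OCc4ccccc4)c(OCc4ccccc4)c(OCc4ccccc4)c2)C3)[C@H](Oc1cc(OCc4ccccc4)cc(OCc4ccccc4)c1)c1ccc(OCc4ccccc4)c(OCc4ccccc4)c1 | intermediate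
13 | 4-(3-O-galloylcatechin-8-yl)flav-3-ene, product of the key step: (2S) in the 2H-chromene, lower unit (2R,3S) with O3' as its tri-O-benzylgallate | C1=C(c2c(OCc4ccccc4)cc(OCc4ccccc4)c3c2O[C@H](c2ccc(OCc4ccccc4)c(OCc4ccccc4)c2)[C@@H](OC(=O)c2cc(OCc4ccccc4)c(OCc4ccccc4)c(OCc4ccccc4)c2)C3)c2c(OCc4ccccc4)cc(OCc4ccccc4)cc2O[C@@H]1c1ccc(OCc4ccccc4)c(OCc4ccccc4)c1 | intermediate
14 | C3 alkylborane (not isolated): BH2 on C3 anti to the C2 aryl, H on C4 syn to boron, lower gallate unchanged | B[C@H]1[C@H](c2c(OCc4ccccc4)cc(OCc4ccccc4)c3c2O[C@H](c2ccc(OCc4ccccc4)c(OCc4ccccc4)c2)[C@@H](OC(=O)c2cc(OCc4ccccc4)c(OCc4ccccc4)c(OCc4ccccc4)c2)C3)c2c(OCc4ccccc4)cc(OCc4ccccc4)cc2O[C@@H]1c1ccc(OCc4ccccc4)c(OCc4ccccc4)c1 | intermediate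
15 | undeca-O-benzyl procyanidin B3 3'-O-gallate, upper (2R,3S,4S) with free 3-hydroxyl, lower (2R,3S) | O[C@H]1[C@H](c2c(OCc4ccccc4)cc(OCc4ccccc4)c3c2O[C@H](c2ccc(OCc4ccccc4)c(OCc4ccccc4)c2)[C@@H](OC(=O)c2cc(OCc4ccccc4)c(OCc4ccccc4)c(OCc4ccccc4)c2)C3)c2c(OCc4ccccc4)cc(OCc4ccccc4)cc2O[C@@H]1c1ccc(OCc4ccccc4)c(OCc4ccccc4)c1 | intermediate
16 | tetradeca-O-benzyl procyanidin B3 3,3'-di-O-gallate | O=C(O[C@H]1[C@H](c2c(OCc4ccccc4)cc(OCc4ccccc4)c3c2O[C@H](c2ccc(OCc4ccccc4)c(OCc4ccccc4)c2)[C@@H](OC(=O)c2cc(OCc4ccccc4)c(OCc4ccccc4)c(OCc4ccccc4)c2)C3)c2c(OCc4ccccc4)cc(OCc4ccccc4)cc2O[C@@H]1c1ccc(OCc4ccccc4)c(OCc4ccccc4)c1)c1cc(OCc4ccccc4)c(OCc4ccccc4)c(OCc4ccccc4)c1 | intermediate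
17 | procyanidin B3 3,3'-di-O-gallate, upper (2R,3S,4S), lower (2R,3S) | O=C(O[C@H]1[C@H](c2c(O)cc(O)c3c2O[C@H](c2ccc(O)c(O)c2)[C@@H](OC(=O)c2cc(O)c(O)c(O)c2)C3)c2c(O)cc(O)cc2O[C@@H]1c1ccc(O)c(O)c1)c1cc(O)c(O)c(O)c1 | target

## Step count and risks

Total: 11 steps. Longest linear sequence: 8 steps (steps 4 to 11 from aldehyde 6; equally steps 1 to 3 and 7 to 11 from catechin 1).

**Step 8 (key step).** The most likely failure is ionisation of the C2–O bond, which is activated by the ring B donor and by the ring D-substituted alkyne, under gold or adventitious acid. This would erode the C2 configuration or transfer the propargyl unit to a ring carbon. A second possibility is attack of a ring D ether oxygen on the activated alkyne. Fallback: from 12, iodonium-induced cyclisation under bicarbonate buffer (I2, NaHCO3, MeCN, rt) closes the same C4–C4a bond and gives the 3-iodoflav-3-ene F1. Palladium-catalysed hydrodeiodination (Bu3SnH, Pd(PPh3)4 cat., THF) then returns to the route at 13. If both ring closures fail, the fallback given under step 9 reaches 16 without 12 or 13.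

**Step 6.** Partial loss of configuration by ion-pair (SN1-like) substitution at the electron-rich benzylic, propargylic carbon is the main risk. Fallback: from 9, acetylation (Ac2O, DMAP, Et3N) gives the propargylic acetate F2. A copper-catalysed enantioconvergent propargylic etherification with 10 (CuOTf·1/2C6H6, the Ph-pybox antipode that delivers the (S)-ether, iPr2NEt, non-nucleophilic solvent, low temperature) proceeds through a copper allenylidene under ligand control and returns at 11. Its own hazard is carbon attack by the ambident phenol, which is why it is not the first choice.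

**Step 7.** Oxidative addition into the di-ortho-oxygenated, electron-rich C8–I bond may be slow. Copper-mediated alkyne homocoupling and loss of the aryloxy group from the propargylic position (erosion at C2) could then compete. Fallback: a copper- and amine-free Negishi alkynylation. From 11, n-BuLi (−78 °C) then ZnCl2 gives the alkynylzinc chloride F3. This is coupled with 5 using Pd(PPh3)4 in THF, the alkynylzinc leaving the ester alone, and the sequence returns at 12.

**Step 9.** Addition of borane to the congested C3=C4 bond may be sluggish, facial discrimination by the C2 aryl may be incomplete, some boron may go to C4, or prolonged exposure to excess borane may begin to reduce the lower gallate. Fallback: give up the relay and form the C4–C8' bond by Lewis-acid condensation of two galloylated catechin units. From 2, esterification with acid 4 (DCC, DMAP, CH2Cl2) gives the 3-O-(tri-O-benzylgalloyl) ester F4, which serves as the nucleophile. Also from 2, DDQ and 2-ethoxyethanol in CH2Cl2 give the 4-(2-ethoxyethoxy) ether F5, and esterification of its 3-hydroxyl with 4 (DCC, DMAP) gives the 3-O-gallate F6. Me3SiOTf (cat.) in CH2Cl2 at −78 °C ionises C4 of F6 and, with the neighbouring ester directing attack trans to O3 and F4 in excess to suppress oligomerisation, C8 of F4 is alkylated. The sequence returns to the route at 16 and makes step 10 unnecessary.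

**Step 4.** The enantioselectivity may be insufficient, or the sense of induction opposite, for this electron-rich aldehyde. Fallback: from 6, ethynylmagnesium bromide (THF, 0 °C) gives the racemic carbinol F7. Kinetic resolution with Candida antarctica lipase B and vinyl acetate separates the antipodes as alcohol and acetate. By the empirical size rule for lipase acylation of secondary alcohols, the (R)-series material is expected as the acetate F2, and methanolysis (K2CO3, MeOH) brings it back to the route at 9.

## Further compounds

F1 | step 8 | 3-iodo derivative of 13 (3-iodo-4-(3-O-galloylcatechin-8-yl)flav-3-ene, C2 as in 13) | IC1=C(c2c(OCc4ccccc4)cc(OCc4ccccc4)c3c2O[C@H](c2ccc(OCc4ccccc4)c(OCc4ccccc4)c2)[C@@H](OC(=O)c2cc(OCc4ccccc4)c(OCc4ccccc4)c(OCc4ccccc4)c2)C3)c2c(OCc4ccccc4)cc(OCc4ccccc4)cc2O[C@@H]1c1ccc(OCc4ccccc4)c(OCc4ccccc4)c1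
F2 | step 6 | (R)-1-[3,4-bis(benzyloxy)phenyl]prop-2-yn-1-yl acetate | C#C[C@@H](OC(C)=O)c1ccc(OCc4ccccc4)c(OCc4ccccc4)c1
F3 | step 7 | alkynylzinc chloride of 11 | Cl[Zn]C#C[C@H](Oc1cc(OCc4ccccc4)cc(OCc4ccccc4)c1)c1ccc(OCc4ccccc4)c(OCc4ccccc4)c1
F4 | step 9 | (2R,3S)-5,7-bis(benzyloxy)-2-[3,4-bis(benzyloxy)phenyl]chroman-3-yl 3,4,5-tris(benzyloxy)benzoate | O=C(O[C@H]1Cc2c(OCc4ccccc4)cc(OCc4ccccc4)cc2O[C@@H]1c1ccc(OCc4ccccc4)c(OCc4ccccc4)c1)c1cc(OCc4ccccc4)c(OCc4ccccc4)c(OCc4ccccc4)c1
F5 | step 9 | (2R,3S,4S)-5,7-bis(benzyloxy)-2-[3,4-bis(benzyloxy)phenyl]-4-(2-ethoxyethoxy)chroman-3-ol | O[C@H]1[C@@H](OCCOCC)c2c(OCc4ccccc4)cc(OCc4ccccc4)cc2O[C@@H]1c1ccc(OCc4ccccc4)c(OCc4ccccc4)c1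
F6 | step 9 | (2R,3S,4S)-5,7-bis(benzyloxy)-2-[3,4-bis(benzyloxy)phenyl]-4-(2-ethoxyethoxy)chroman-3-yl 3,4,5-tris(benzyloxy)benzoate | O=C(O[C@H]1[C@@H](OCCOCC)c2c(OCc4ccccc4)cc(OCc4ccccc4)cc2O[C@@H]1c1ccc(OCc4ccccc4)c(OCc4ccccc4)c1)c1cc(OCc4ccccc4)c(OCc4ccccc4)c(OCc4ccccc4)c1
F7 | step 4 | racemic 1-[3,4-bis(benzyloxy)phenyl]prop-2-yn-1-ol | C#CC(O)c1ccc(OCc4ccccc4)c(OCc4ccccc4)c1
A1 | alternative 1 | bis(trans-epoxide) bis(tert-butyldimethylsilyl ether): C4 diarylmethine carrying silyloxy ring A, silyloxy ring D and both 2-aryl-oxirane chains | c1(ccc(OCc4ccccc4)c(OCc4ccccc4)c1)[C@@H]1O[C@H]1[C@H](c1c(OCc4ccccc4)cc(OCc4ccccc4)c(C[C@@H]2O[C@H]2c2ccc(OCc4ccccc4)c(OCc4ccccc4)c2)c1O[Si](C)(C)C(C)(C)C)c1c(OCc4ccccc4)cc(OCc4ccccc4)cc1O[Si](C)(C)C(C)(C)C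
A2 | alternative 1 | octa-O-benzyl catechin-(4 to 8')-catechin with free O3H and O3'H | O[C@H]1[C@H](c2c(OCc4ccccc4)cc(OCc4ccccc4)c3c2O[C@H](c2ccc(OCc4ccccc4)c(OCc4ccccc4)c2)[C@@H](O)C3)c2c(OCc4ccccc4)cc(OCc4ccccc4)cc2O[C@@H]1c1ccc(OCc4ccccc4)c(OCc4ccccc4)c1
A3 | alternative 2 | 5,7-bis(benzyloxy)-2-phenyl-4H-1,3,2-benzodioxaborin bearing at C4 the 3'-O-(tri-O-benzylgalloyl) lower unit (either C4 epimer) | c1ccccc1B1Oc2cc(OCc4ccccc4)cc(OCc4ccccc4)c2C(O1)c1c(OCc4ccccc4)cc(OCc4ccccc4)c2c1O[C@H](c1ccc(OCc4ccccc4)c(OCc4ccccc4)c1)[C@@H](OC(=O)c1cc(OCc4ccccc4)c(OCc4ccccc4)c(OCc4ccccc4)c1)C2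
A4 | alternative 2 | (E)-2-[3,4-bis(benzyloxy)phenyl]ethenyl 3,4,5-tris(benzyloxy)benzoate | O=C(O/C=C/c1ccc(OCc4ccccc4)c(OCc4ccccc4)c1)c1cc(OCc4ccccc4)c(OCc4ccccc4)c(OCc4ccccc4)c1
A5 | alternative 2 | tetradeca-O-benzyl ether of the target (identical with 16) | O=C(O[C@H]1[C@H](c2c(OCc4ccccc4)cc(OCc4ccccc4)c3c2O[C@H](c2ccc(OCc4ccccc4)c(OCc4ccccc4)c2)[C@@H](OC(=O)c2cc(OCc4ccccc4)c(OCc4ccccc4)c(OCc4ccccc4)c2)C3)c2c(OCc4ccccc4)cc(OCc4ccccc4)cc2O[C@@H]1c1ccc(OCc4ccccc4)c(OCc4ccccc4)c1)c1cc(OCc4ccccc4)c(OCc4ccccc4)c(OCc4ccccc4)c1
A6 | alternative 3 | methyl 3,5-dioxohexanoate carrying at C2 the 3-aryl-3-oxo-1-(O-silyl lower unit)propyl group, C4 as in the target, epimeric at the ester-bearing carbon | CC(=O)CC(=O)C(C(=O)OC)[C@H](CC(=O)c1ccc(OCc4ccccc4)c(OCc4ccccc4)c1)c1c(OCc4ccccc4)cc(OCc4ccccc4)c2c1O[C@H](c1ccc(OCc4ccccc4)c(OCc4ccccc4)c1)[C@@H](O[Si](C)(C)C(C)(C)C)C2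
A7 | alternative 3 | 5,7-dihydroxy-4-(O-silyl tetra-O-benzylcatechin-8-yl)flav-2-ene with ring B benzylated | C1(c5ccc(OCc4ccccc4)c(OCc4ccccc4)c5)=C[C@H](c2c(OCc4ccccc4)cc(OCc4ccccc4)c3c2O[C@H](c2ccc(OCc4ccccc4)c(OCc4ccccc4)c2)[C@@H](O[Si](C)(C)C(C)(C)C)C3)c2c(O)cc(O)cc2O1
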